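Slowness is not what held the chain figure down in the larch run. In the larch run free monomer read 0.1% at 4.00 h, while monomer in chains read 23.3% then and 23.0% at 50.0 h. So each molecule of free monomer seems to meet one fork, once, and you will be measuring how that fork fell.

You take over these flasks, and these runs stand behind them:

| flask | free monomer | pre-initiator | temperature | remark | time |
|---|---|---|---|---|---|
| larch | 3 M | 10 mM | 85 °C | run made earlier |  |
| cedar | 3 M | 22 mM | 120 °C | run made earlier |  |
| teal | 3.0 M | 15 mM | 150 °C |  | 2.0 h |
| violet | 3.0 M | 15 mM | 130 °C |  | 2.0 h |
| red | 3.0 M | 15 mM | 90 °C |  | 2.0 h |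
| green | 3.0 M | 15 mM | 110 °C |  | 2.0 h |

- larch (time / h: monomer in chains / %, free monomer / %): 4.00: 23.3, 0.1; 8.00: 23.2, 1.0; 20.0: 23.3, 0; 50.0: 23.0, 0
- cedar (time / h: monomer in chains / %, free monomer / %): 2.00: 12.7, 0.1; 4.00: 12.3, 0; 6.00: 13.1, 0; 8.00: 12.8, 0.4

(standard deviation of a reading: 0.5 percentage points)

- the analysis behind the earlier runs scatters by 0.5 percentage points, standard deviation

- the flask that comes out highest in amount of monomer in chains, in percent of the free monomer charged, or "all alike" when all lie within 1.5 percentage points (teal / violet / red / green / all alike)
- monomer in chains at the end, in percent of the free monomer charged, teal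
- monomer in chains at the end, in percent of the free monomer charged, violet
- monomer in chains at the end, in percent of the free monomer charged, red
- monomer in chains at the end, in percent of the free monomer charged, green

Follow one molecule. Its chain odds, a selectivity factor, are its share in chains over its share gone elsewhere. Larch averages 23.2%, which is odds of 0.302. Cedar averages 12.7%, or 0.146: lower odds, although hotter and charged with more pre-initiator.

I assume the odds go in proportion to c(pre-initiator), which these two runs, differing in temperature too, do not test. Per unit of it, larch then reads 4.56 times cedar. That gives the halving width, the temperature rise that halves the odds at a fixed charge: 16.0 K.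

At your charge my reckoning gives red 26.7%, green 13.3% and violet 6.05%. For teal I reckon odds of 0.0271, so 2.64%.

The forecast names red, with red 24%, green 14%, violet 8% and teal 5%. That is below mine at red and above mine at teal. Its ground: “It is losing a one-time competition with a side reaction that also eats monomer”. Leave the baths as set: larch read flat from 4.00 h to 50.0 h, though its earliest reading comes later than your 2.0 h.

Red came out highest at 24.5%, then green 13.9%, violet 7.00% and teal 3.33%, so the forecast's order stands.

    free monomer + initiator → living end + monomer in chains (k = 0.00686 M⁻¹ min⁻¹, Ea = 70.0 kJ mol⁻¹)
    free monomer + living end → monomer in chains + living end, rate k2*[living end]*[free monomer] (k = 196 M⁻¹ min⁻¹, Ea = 47.0 kJ mol⁻¹)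
    pre-initiator → initiator (k = 0.0649 min⁻¹, Ea = 105 kJ mol⁻¹)
    free monomer + monomer in chains → side product (k = 0.0233 M⁻¹ min⁻¹, Ea = 91.0 kJ mol⁻¹)
    free monomer → uncatalysed product (k = 0.0942 min⁻¹, Ea = 94.0 kJ mol⁻¹)
    (constants at 90 °C)

In teal at 0.00140 h, free monomer had a half-life of 0.089 min by the step to uncatalysed product and 2.9 min by the growth step into chains. By 1.00 h teal's free monomer stood at 0%, with 95.6% uncatalysed product and 3.33% in chains, and at 20.0 h monomer in chains stood at 3.33%. Red and teal together give a halving width of 18.5 K, against my 16.0 K. For teal's neighbour, charged with 0.060 M of pre-initiator, my width and proportion give 9.78%; that flask holds 10.2%.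

(The runs were generated by integration for substances that don't exist; noise was put on by code.)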